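Z climbed faster early in the south-west run than late: 21.3% in the first 8.00 min, but 4.1 percentage points in the last 10.0 min.

common to all: G 1.8 M

| charge | Q | remark | time |
|---|---|---|---|
| south-west | 1.2 M | run made earlier |  |
| dawn | 1.44 M |  | 1.0 h |
| autumn | 1.80 M |  | 1.0 h |
| summer | 2.70 M |  | 1.0 h |

south-west run (percent of the G charged)

| time / min | Z / % | J / % |
|---|---|---|
| 8.00 | 21.3 | 0 |
| 15.0 | 30.5 | 0 |
| 20.0 | 34.4 | 0 |
| 30.0 | 40.6 | 0.1 |
| 40.0 | 44.7 | 0 |

(scatter of a reading: 1 percentage point)

- the analysis behind the earlier runs scatters by 1 percentage point, standard deviation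
- on the list of suspects stand: X + Q <-> D + J; Q <-> E; G + Q <-> D + Z; Z + Q <-> D + X
- no earlier run changes the charge of Q; that part of a forecast is a guess

- final Z, as a percentage of the G charged, for each flask in turn (dawn, autumn, summer)

I wanted the point where each flask stalls, so I counted one D made and one Q lost for each Z formed. Q was the limiting reagent in the south-west run. I called Z times D over G times Q, at the point where the forward and back rates balance, the stall quotient.

First I needed the forward constant. The first reading gave 0.383 M of Z. I replaced the falling G and Q by their midpoint values and got 0.0296 /M/min. The exact curve gave 0.0303 /M/min, so the mean cost 2.50%.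

Then I took two ways to the quotient. Over the last interval, mean Z was 0.768 M. The forward rate should have been 0.0132 M/min, but the flask made 0.00738 M/min. I took the gap as the way back, and that gave a quotient of 3.00. This is rough, since each reading scatters by 1 point.

The second way put the last reading straight into the quotient and gave 1.64, which is lower. That way cheats. Z was still rising at that reading, so I kept the rate balance.

With 3.00, the stalls came to 56.1% at dawn, 63.4% in autumn and 75.0% in summer. I committed to these as upper marks for the hour.

The forecast was lower, with 51%, 58% and 68%, "Taking the reversible step as the main picture".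

The flasks gave 54.6%, 62.4% and 72.9%.

    X + Q ⇌ D + J (K = 0.830, k = 3.90 × 10⁻⁴ /M/s)
    Q ⇌ E (K = 0.540, k = 1.70 × 10⁻⁴ /s)
    G + Q ⇌ D + Z (K = 12.0, k = 5.40 × 10⁻⁴ /M/s)
    Z + Q ⇌ D + X (K = 0.430, k = 4.60 × 10⁻⁵ /M/s)

By my count, the autumn flask ended the hour at a quotient of 2.75 and the summer flask at 2.54. Both stood below my 3.00, and the step's own constant is 12. My count left 37.6% of the Q in the autumn flask, but 18% stood there, with 0.207 M of E beside it. The autumn flask without the using up of Q reached 75.6% of Z, against 62.4%.

The earlier runs and the new flask are calculated on assumed constants, noise included.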